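**Plan**

- Retrosynthesis: the five benzyl ethers are removed first; the diarylchroman is then cut at O1–C2 (Mitsunobu ether closure after reduction of a chroman-2-one), and that lactone is cut at C3–C4 and at O1–C2(acyl).
- Enabling feature: in the 3,4-diarylchroman O1 sits on C8a, ortho to C4a–C4, so O1–C8a–C4a–C4 is a masked o-quinone methide whose methide carbon C4 carries the isoflavan B ring. C2–C3 with the catechol-type ring is an arylacetic acid.
- The quinone methide comes from an o-hydroxybenzhydryl sulfone, cut at the C4–aryl bond (5'-lithio-isoflavan plus 4-benzyloxysalicylaldehyde). The isoflavan is cut at O1–C2 (Mitsunobu) and C3–C4 (auxiliary alkylation).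
- Forward order: isoflavan pyran ring (step 12), benzhydryl C–C bond (step 13), pyranone ring by the formal [4+2] (step 18), then reduction, re-closure of the chroman ether (step 20) and global hydrogenolysis.
- Stereochemistry: isoflavan C3 (R) from an (R)-4-benzyloxazolidinone alkylation; chroman C4 (S) from the chiral isothiourea; chroman C3 (R) by base equilibration to the 3,4-trans lactone.

Key step: step 18

Remark: the sense of induction of the isothiourea at the methide carbon is assigned by analogy with its anti-selective additions to s-cis enones; both catalyst antipodes are commercial, and the one meant in step 18 is the one that delivers 4S.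

**Route**

Step 1
Reactants: 1 2-hydroxy-4-methoxybenzaldehyde
Product: 2 5-bromo-2-hydroxy-4-methoxybenzaldehyde
Conditions: Br2, CH2Cl2, 0 °C → rt
Reagents that add atoms: bromine, BrBr
Why: Electrophilic aromatic bromination should go to C5, which is para to OH and ortho to OMe and is the only doubly activated position not flanked by two substituents.

Step 2
Reactants: 2 5-bromo-2-hydroxy-4-methoxybenzaldehyde
Product: 3 2-(benzyloxy)-5-bromo-4-methoxybenzaldehyde
Conditions: BnBr, K2CO3, DMF, 50 °C
Reagents that add atoms: benzyl bromide, BrCc1ccccc1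
Why: Williamson etherification of the only phenol, which protects the future 2'-OH as a benzyl ether that survives all steps up to the final hydrogenolysis.

Step 3
Reactants: 3 2-(benzyloxy)-5-bromo-4-methoxybenzaldehyde
Product: 5 2-[2-(benzyloxy)-5-bromo-4-methoxyphenyl]acetaldehyde, via methyl enol ether 4 (not isolated)
Conditions: Ph3P(CH2OMe)Cl, KOt-Bu, THF, 0 °C → rt; then 3 M aq. HCl, 50 °C
Reagents that add atoms: (methoxymethyl)triphenylphosphonium chloride, COC[P+](c1ccccc1)(c1ccccc1)c1ccccc1.[Cl-]; water, O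
Why: Wittig methoxymethylenation followed by acid hydrolysis of the enol ether is the standard one-carbon homologation of an aryl aldehyde, and the aryl bromide and benzyl ether are inert to both stages.

Step 4
Reactants: 5 2-[2-(benzyloxy)-5-bromo-4-methoxyphenyl]acetaldehyde
Product: 6 2-[2-(benzyloxy)-5-bromo-4-methoxyphenyl]acetic acid
Conditions: NaClO2, NaH2PO4, 2-methyl-2-butene, t-BuOH/THF/H2O, rt
Reagents that add atoms: sodium chlorite, [Na+].[O-]Cl=O
Why: Pinnick oxidation converts the enolisable arylacetaldehyde to the acid under buffered conditions, with the alkene scavenger keeping hypochlorous acid away from the electron-rich ring.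

Step 5
Reactants: 6 2-[2-(benzyloxy)-5-bromo-4-methoxyphenyl]acetic acid; 7 (R)-4-benzyloxazolidin-2-one
Product: 9 (R)-4-benzyl-3-{2-[2-(benzyloxy)-5-bromo-4-methoxyphenyl]acetyl}oxazolidin-2-one, via mixed pivalic anhydride 8 (not isolated)
Conditions: t-BuCOCl, Et3N, THF, −20 °C; then 7, LiCl, rt
Reagents that add atoms: none
Why: N-acylation of the Evans oxazolidinone through the mixed pivalic anhydride (LiCl/Et3N protocol) is routine for arylacetic acids, and attack at the unhindered acyl carbon is favoured.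

Step 6
Reactants: 10 4-(benzyloxy)-2-hydroxybenzaldehyde
Product: 11 4-(benzyloxy)-2-(methoxymethoxy)benzaldehyde
Conditions: MOMCl, i-Pr2NEt, CH2Cl2, 0 °C → rt
Reagents that add atoms: chloromethyl methyl ether, COCCl
Why: O-alkylation with MOMCl gives an acetal on the phenol that will close the isoflavan ring, and this group can later be removed by acid without touching benzyl ethers or the aryl bromide.

Step 7
Reactants: 11 4-(benzyloxy)-2-(methoxymethoxy)benzaldehyde
Product: 12 [4-(benzyloxy)-2-(methoxymethoxy)phenyl]methanol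
Conditions: NaBH4, MeOH/THF, 0 °C
Reagents that add atoms: none
Why: Borohydride reduction of the aldehyde to the benzylic alcohol is chemoselective and leaves both ethers intact.

Step 8
Reactants: 12 [4-(benzyloxy)-2-(methoxymethoxy)phenyl]methanol
Product: 13 4-(benzyloxy)-1-(bromomethyl)-2-(methoxymethoxy)benzene
Conditions: CBr4, PPh3, CH2Cl2, 0 °C; used crude at once
Reagents that add atoms: carbon tetrabromide, BrC(Br)(Br)Br
Why: The Appel reaction makes the benzylic bromide under neutral conditions, so the acid-labile MOM acetal survives; the electron-rich bromide is used without storage.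

Step 9
Reactants: 9 (R)-4-benzyl-3-{2-[2-(benzyloxy)-5-bromo-4-methoxyphenyl]acetyl}oxazolidin-2-one; 13 4-(benzyloxy)-1-(bromomethyl)-2-(methoxymethoxy)benzene
Product: 15 (R)-4-benzyl-3-{(2R)-2-[2-(benzyloxy)-5-bromo-4-methoxyphenyl]-3-[4-(benzyloxy)-2-(methoxymethoxy)phenyl]propanoyl}oxazolidin-2-one, via sodium Z-enolate 14 (not isolated)
Conditions: NaHMDS, THF, −78 °C; then 13, −78 → −30 °C
Reagents that add atoms: none
Why: Evans asymmetric alkylation: the chelated Z-enolate is shielded on one face by the benzyl group at C4 of the auxiliary, so the benzylic bromide should enter anti to it and set the (2R) centre that becomes isoflavan C3.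

Step 10
Reactants: 15 (R)-4-benzyl-3-{(2R)-2-[2-(benzyloxy)-5-bromo-4-methoxyphenyl]-3-[4-(benzyloxy)-2-(methoxymethoxy)phenyl]propanoyl}oxazolidin-2-one
Product: 16 (2R)-2-[2-(benzyloxy)-5-bromo-4-methoxyphenyl]-3-[4-(benzyloxy)-2-(methoxymethoxy)phenyl]propan-1-ol
Conditions: LiBH4, MeOH (1 equiv), THF, 0 °C
Reagents that add atoms: none
Why: Reductive cleavage of the N-acyl oxazolidinone by LiBH4 proceeds by hydride attack at the exocyclic carbonyl without enolisation, so the α-aryl centre should be kept and the auxiliary recovered.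

Step 11
Reactants: 16 (2R)-2-[2-(benzyloxy)-5-bromo-4-methoxyphenyl]-3-[4-(benzyloxy)-2-(methoxymethoxy)phenyl]propan-1-ol
Product: 17 5-(benzyloxy)-2-{(2R)-2-[2-(benzyloxy)-5-bromo-4-methoxyphenyl]-3-hydroxypropyl}phenol
Conditions: conc. HCl (cat.), MeOH/THF, 50 °C
Reagents that add atoms: none
Why: Acid-catalysed acetal exchange removes the MOM group selectively, because benzyl ethers, the methyl ether, the aryl bromide and the primary alcohol are stable to dilute methanolic HCl.

Step 12
Reactants: 17 5-(benzyloxy)-2-{(2R)-2-[2-(benzyloxy)-5-bromo-4-methoxyphenyl]-3-hydroxypropyl}phenol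
Product: 18 (3R)-7-(benzyloxy)-3-[2-(benzyloxy)-5-bromo-4-methoxyphenyl]chroman
Conditions: PPh3, DIAD, THF, 0 °C → rt
Reagents that add atoms: none
Why: Intramolecular Mitsunobu etherification (6-exo-tet attack of the only free phenol on the activated primary alcohol) closes the isoflavan pyran ring without involving C3.

Step 13
Reactants: 18 (3R)-7-(benzyloxy)-3-[2-(benzyloxy)-5-bromo-4-methoxyphenyl]chroman; 10 4-(benzyloxy)-2-hydroxybenzaldehyde
Product: 21 5-(benzyloxy)-2-[{4-(benzyloxy)-2-methoxy-5-[(3R)-7-(benzyloxy)chroman-3-yl]phenyl}(hydroxy)methyl]phenol as a mixture of carbinol epimers, via aryllithium 19 (not isolated), via sodium phenoxide 20 (not isolated)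
Conditions: 18, n-BuLi, THF, −78 °C; 10 (1.5 equiv), NaH, THF, 0 °C, added at −78 °C, then → 0 °C; aq. NH4Cl
Reagents that add atoms: none
Why: Bromine–lithium exchange outruns deprotonation at −78 °C and the aryllithium adds 1,2 to the formyl group of the pre-formed salicylaldehyde phenoxide (the usual way to o-hydroxybenzhydrols); the carbinol centre need not be controlled because it becomes sp2 in the quinone methide.

Step 14
Reactants: 21 5-(benzyloxy)-2-[{4-(benzyloxy)-2-methoxy-5-[(3R)-7-(benzyloxy)chroman-3-yl]phenyl}(hydroxy)methyl]phenol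
Product: 22 5-(benzyloxy)-2-[{4-(benzyloxy)-2-methoxy-5-[(3R)-7-(benzyloxy)chroman-3-yl]phenyl}(4-methylbenzenesulfonyl)methyl]phenol as a mixture of epimers at the sulfonyl carbon
Conditions: p-TolSO2H (2 equiv), CH2Cl2, rt
Reagents that add atoms: p-toluenesulfinic acid, Cc1ccc(cc1)S(O)=O
Why: SN1-type sulfination: the sulfinic acid is acidic enough to ionise the carbinol to a cation stabilised by ortho/para oxygen on both rings, and capture at sulfur gives the thermodynamically preferred sulfone.

Step 15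
Reactants: 23 2,3-dihydroxy-4-methoxybenzaldehyde
Product: 24 2,3-bis(benzyloxy)-4-methoxybenzaldehyde
Conditions: BnBr (2.5 equiv), K2CO3, DMF, 60 °C
Reagents that add atoms: benzyl bromide, BrCc1ccccc1
Why: Double Williamson etherification masks the catechol, which would otherwise be acylated and oxidised in the later steps.

Step 16
Reactants: 24 2,3-bis(benzyloxy)-4-methoxybenzaldehyde
Product: 26 2-[2,3-bis(benzyloxy)-4-methoxyphenyl]acetaldehyde, via methyl enol ether 25 (not isolated)
Conditions: Ph3P(CH2OMe)Cl, KOt-Bu, THF, 0 °C → rt; then 3 M aq. HCl, 50 °C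
Reagents that add atoms: (methoxymethyl)triphenylphosphonium chloride, COC[P+](c1ccccc1)(c1ccccc1)c1ccccc1.[Cl-]; water, O
Why: The same Wittig methoxymethylenation and enol ether hydrolysis as in step 3 homologates the aldehyde by one carbon.

Step 17
Reactants: 26 2-[2,3-bis(benzyloxy)-4-methoxyphenyl]acetaldehyde
Product: 27 2-[2,3-bis(benzyloxy)-4-methoxyphenyl]acetic acid
Conditions: NaClO2, NaH2PO4, 2-methyl-2-butene, t-BuOH/THF/H2O, rt
Reagents that add atoms: sodium chlorite, [Na+].[O-]Cl=O
Why: Pinnick oxidation gives the arylacetic acid that serves as the enolate precursor of the key step.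

Step 18
Reactants: 22 5-(benzyloxy)-2-[{4-(benzyloxy)-2-methoxy-5-[(3R)-7-(benzyloxy)chroman-3-yl]phenyl}(4-methylbenzenesulfonyl)methyl]phenol; 27 2-[2,3-bis(benzyloxy)-4-methoxyphenyl]acetic acid
Product: 30 (3R,4S)-7-(benzyloxy)-3-[2,3-bis(benzyloxy)-4-methoxyphenyl]-4-{4-(benzyloxy)-2-methoxy-5-[(3R)-7-(benzyloxy)chroman-3-yl]phenyl}chroman-2-one, via mixed pivalic anhydride 28 (not isolated), via o-quinone methide 29 (not isolated)
Conditions: 27 (1.5 equiv), t-BuCOCl, i-Pr2NEt, CH2Cl2, 0 °C; then 22, (2R,3S)-HyperBTM (10 mol %), Cs2CO3, 0 °C → rt; then DBU (20 mol %), rt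
Reagents that add atoms: none
Why: Carbonate deprotonates the phenol of 22 and expels p-toluenesulfinate to give the E-configured o-quinone methide 29, while the isothiourea is N-acylated by anhydride 28 and the acyl ammonium ion is deprotonated to a Z-ammonium enolate held coplanar by the 1,5-O···S contact. The enolate carbon adds to the methide carbon (C3–C4), and the phenoxide so formed attacks the acyl ammonium carbonyl (6-exo-trig addition–elimination), forming O1–C2, closing the pyranone ring and freeing the catalyst; this is the known isothiourea-catalysed Michael addition–lactonisation of C1-ammonium enolates with o-quinone methides released in situ from 2-(sulfonylmethyl)phenols. C4 is set by the catalyst, whose stereodirecting phenyl group blocks one enolate face so that the compact transition state fixes which face of the planar methide carbon is attacked. C3 is set by the same enolate face and, being benzylic and α to the lactone carbonyl, is then equilibrated by DBU to the more stable 3,4-trans arrangement without touching C4. The step needs face selectivity at the methide carbon and a trans outcome: the ortho-methoxy aryl group on the methide carbon should enforce the E geometry and one reactive conformation of 29, and the acidity of H3 secures trans; a phenol that is O-acylated by 28 is itself an aryl ester that the catalyst can re-enter, so that pathway is not a dead end. The isoflavan stereocentre is remote from C4 and is not expected to compete with the catalyst.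

Step 19
Reactants: 30 (3R,4S)-7-(benzyloxy)-3-[2,3-bis(benzyloxy)-4-methoxyphenyl]-4-{4-(benzyloxy)-2-methoxy-5-[(3R)-7-(benzyloxy)chroman-3-yl]phenyl}chroman-2-one
Product: 31 (2R,3S)-2-[2,3-bis(benzyloxy)-4-methoxyphenyl]-3-[4-(benzyloxy)-2-hydroxyphenyl]-3-{4-(benzyloxy)-2-methoxy-5-[(3R)-7-(benzyloxy)chroman-3-yl]phenyl}propan-1-ol
Conditions: LiAlH4, THF, 0 °C; Rochelle salt work-up
Reagents that add atoms: none
Why: Hydride reduction of the aryl ester lactone to the phenol and primary alcohol is fast at 0 °C, so the intermediate aldehyde should be reduced before its α-centre can enolise.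

Step 20
Reactants: 31 (2R,3S)-2-[2,3-bis(benzyloxy)-4-methoxyphenyl]-3-[4-(benzyloxy)-2-hydroxyphenyl]-3-{4-(benzyloxy)-2-methoxy-5-[(3R)-7-(benzyloxy)chroman-3-yl]phenyl}propan-1-ol
Product: 32 (3R,4S)-7-(benzyloxy)-3-[2,3-bis(benzyloxy)-4-methoxyphenyl]-4-{4-(benzyloxy)-2-methoxy-5-[(3R)-7-(benzyloxy)chroman-3-yl]phenyl}chroman
Conditions: PPh3, DIAD, THF, 0 °C → rt
Reagents that add atoms: none
Why: Intramolecular Mitsunobu etherification (6-exo-tet) of the single free phenol with the primary alcohol re-forms O1–C2 at a CH2 carbon, so neither stereocentre is involved.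

Step 21
Reactants: 32 (3R,4S)-7-(benzyloxy)-3-[2,3-bis(benzyloxy)-4-methoxyphenyl]-4-{4-(benzyloxy)-2-methoxy-5-[(3R)-7-(benzyloxy)chroman-3-yl]phenyl}chroman
Product: 33 (3R,4S)-3-(2,3-dihydroxy-4-methoxyphenyl)-4-{4-hydroxy-2-methoxy-5-[(3R)-7-hydroxychroman-3-yl]phenyl}chroman-7-ol
Conditions: H2 (1 atm), 10% Pd/C, EtOAc/MeOH, rt, degassed solvents
Reagents that add atoms: none
Why: Catalytic hydrogenolysis cleaves the five benzylic C–O bonds, while the chroman ether C–O bonds are not benzylic and the diarylmethine C4 carries no leaving group, so the skeleton and all three stereocentres should be retained.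

**Compound list**

1 | 2-hydroxy-4-methoxybenzaldehyde | COc1ccc(C=O)c(O)c1 | starting material
2 | 5-bromo-2-hydroxy-4-methoxybenzaldehyde | COc1cc(O)c(C=O)cc1Br | intermediate
3 | 2-(benzyloxy)-5-bromo-4-methoxybenzaldehyde | COc1cc(OCc2ccccc2)c(C=O)cc1Br | intermediate
4 | 1-(benzyloxy)-4-bromo-5-methoxy-2-(2-methoxyethenyl)benzene (E/Z mixture) | COC=Cc1cc(Br)c(OC)cc1OCc1ccccc1 | intermediate
5 | 2-[2-(benzyloxy)-5-bromo-4-methoxyphenyl]acetaldehyde | COc1cc(OCc2ccccc2)c(CC=O)cc1Br | intermediate
6 | 2-[2-(benzyloxy)-5-bromo-4-methoxyphenyl]acetic acid | COc1cc(OCc2ccccc2)c(CC(=O)O)cc1Br | intermediate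
7 | (R)-4-benzyloxazolidin-2-one | O=C1N[C@H](Cc2ccccc2)CO1 | starting material
8 | 2-[2-(benzyloxy)-5-bromo-4-methoxyphenyl]acetic pivalic anhydride | COc1cc(OCc2ccccc2)c(CC(=O)OC(=O)C(C)(C)C)cc1Br | intermediate
9 | (R)-4-benzyl-3-{2-[2-(benzyloxy)-5-bromo-4-methoxyphenyl]acetyl}oxazolidin-2-one | COc1cc(OCc2ccccc2)c(CC(=O)N2[C@H](Cc3ccccc3)COC2=O)cc1Br | intermediate
10 | 4-(benzyloxy)-2-hydroxybenzaldehyde | O=Cc1ccc(OCc2ccccc2)cc1O | starting material
11 | 4-(benzyloxy)-2-(methoxymethoxy)benzaldehyde | COCOc1cc(OCc2ccccc2)ccc1C=O | intermediate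
12 | [4-(benzyloxy)-2-(methoxymethoxy)phenyl]methanol | COCOc1cc(OCc2ccccc2)ccc1CO | intermediate
13 | 4-(benzyloxy)-1-(bromomethyl)-2-(methoxymethoxy)benzene | COCOc1cc(OCc2ccccc2)ccc1CBr | intermediate
14 | sodium Z-enolate of 9 | [Na+].COc1cc(OCc2ccccc2)c(/C=C(\[O-])N2[C@H](Cc3ccccc3)COC2=O)cc1Br | intermediate
15 | (R)-4-benzyl-3-{(2R)-2-[2-(benzyloxy)-5-bromo-4-methoxyphenyl]-3-[4-(benzyloxy)-2-(methoxymethoxy)phenyl]propanoyl}oxazolidin-2-one | COc1cc(OCc2ccccc2)c([C@@H](Cc2ccc(OCc3ccccc3)cc2OCOC)C(=O)N2[C@H](Cc3ccccc3)COC2=O)cc1Br | intermediate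
16 | (2R)-2-[2-(benzyloxy)-5-bromo-4-methoxyphenyl]-3-[4-(benzyloxy)-2-(methoxymethoxy)phenyl]propan-1-ol | COc1cc(OCc2ccccc2)c([C@@H](Cc2ccc(OCc3ccccc3)cc2OCOC)CO)cc1Br | intermediate
17 | 5-(benzyloxy)-2-{(2R)-2-[2-(benzyloxy)-5-bromo-4-methoxyphenyl]-3-hydroxypropyl}phenol | COc1cc(OCc2ccccc2)c([C@@H](Cc2ccc(OCc3ccccc3)cc2O)CO)cc1Br | intermediate
18 | (3R)-7-(benzyloxy)-3-[2-(benzyloxy)-5-bromo-4-methoxyphenyl]chroman | COc1cc(OCc2ccccc2)c([C@@H]2COc3cc(OCc4ccccc4)ccc3C2)cc1Br | intermediate
19 | {4-(benzyloxy)-2-methoxy-5-[(3R)-7-(benzyloxy)chroman-3-yl]phenyl}lithium | COc1cc(OCc2ccccc2)c([C@@H]2COc3cc(OCc4ccccc4)ccc3C2)cc1[Li] | intermediate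
20 | sodium 5-(benzyloxy)-2-formylphenoxide | [Na+].[O-]c1cc(OCc2ccccc2)ccc1C=O | intermediate
21 | 5-(benzyloxy)-2-[{4-(benzyloxy)-2-methoxy-5-[(3R)-7-(benzyloxy)chroman-3-yl]phenyl}(hydroxy)methyl]phenol (carbinol epimers) | COc1cc(OCc2ccccc2)c([C@@H]2COc3cc(OCc4ccccc4)ccc3C2)cc1C(O)c1ccc(OCc2ccccc2)cc1O | intermediate
22 | 5-(benzyloxy)-2-[{4-(benzyloxy)-2-methoxy-5-[(3R)-7-(benzyloxy)chroman-3-yl]phenyl}(4-methylbenzenesulfonyl)methyl]phenol (epimers at the sulfonyl carbon) | COc1cc(OCc2ccccc2)c([C@@H]2COc3cc(OCc4ccccc4)ccc3C2)cc1C(c1ccc(OCc2ccccc2)cc1O)S(=O)(=O)c1ccc(C)cc1 | intermediate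
23 | 2,3-dihydroxy-4-methoxybenzaldehyde | COc1ccc(C=O)c(O)c1O | starting material
24 | 2,3-bis(benzyloxy)-4-methoxybenzaldehyde | COc1ccc(C=O)c(OCc2ccccc2)c1OCc1ccccc1 | intermediate
25 | 2,3-bis(benzyloxy)-1-methoxy-4-(2-methoxyethenyl)benzene (E/Z mixture) | COC=Cc1ccc(OC)c(OCc2ccccc2)c1OCc1ccccc1 | intermediate
26 | 2-[2,3-bis(benzyloxy)-4-methoxyphenyl]acetaldehyde | COc1ccc(CC=O)c(OCc2ccccc2)c1OCc1ccccc1 | intermediate
27 | 2-[2,3-bis(benzyloxy)-4-methoxyphenyl]acetic acid | COc1ccc(CC(=O)O)c(OCc2ccccc2)c1OCc1ccccc1 | intermediate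
28 | 2-[2,3-bis(benzyloxy)-4-methoxyphenyl]acetic pivalic anhydride | COc1ccc(CC(=O)OC(=O)C(C)(C)C)c(OCc2ccccc2)c1OCc1ccccc1 | intermediate
29 | 3-(benzyloxy)-6-({4-(benzyloxy)-2-methoxy-5-[(3R)-7-(benzyloxy)chroman-3-yl]phenyl}methylidene)cyclohexa-2,4-dien-1-one (o-quinone methide, E expected) | COc1cc(OCc2ccccc2)c([C@@H]2COc3cc(OCc4ccccc4)ccc3C2)cc1C=C1C=CC(OCc2ccccc2)=CC1=O | intermediate
30 | (3R,4S)-7-(benzyloxy)-3-[2,3-bis(benzyloxy)-4-methoxyphenyl]-4-{4-(benzyloxy)-2-methoxy-5-[(3R)-7-(benzyloxy)chroman-3-yl]phenyl}chroman-2-one (trans) | COc1cc(OCc2ccccc2)c([C@@H]2COc3cc(OCc4ccccc4)ccc3C2)cc1[C@@H]1c2ccc(OCc3ccccc3)cc2OC(=O)[C@H]1c1ccc(OC)c(OCc2ccccc2)c1OCc1ccccc1 | intermediate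
31 | (2R,3S)-2-[2,3-bis(benzyloxy)-4-methoxyphenyl]-3-[4-(benzyloxy)-2-hydroxyphenyl]-3-{4-(benzyloxy)-2-methoxy-5-[(3R)-7-(benzyloxy)chroman-3-yl]phenyl}propan-1-ol | COc1cc(OCc2ccccc2)c([C@@H]2COc3cc(OCc4ccccc4)ccc3C2)cc1[C@H](c1ccc(OCc2ccccc2)cc1O)[C@@H](CO)c1ccc(OC)c(OCc2ccccc2)c1OCc1ccccc1 | intermediate
32 | (3R,4S)-7-(benzyloxy)-3-[2,3-bis(benzyloxy)-4-methoxyphenyl]-4-{4-(benzyloxy)-2-methoxy-5-[(3R)-7-(benzyloxy)chroman-3-yl]phenyl}chroman | COc1cc(OCc2ccccc2)c([C@@H]2COc3cc(OCc4ccccc4)ccc3C2)cc1[C@@H]1c2ccc(OCc3ccccc3)cc2OC[C@H]1c1ccc(OC)c(OCc2ccccc2)c1OCc1ccccc1 | intermediate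
33 | (3R,4S)-3-(2,3-dihydroxy-4-methoxyphenyl)-4-{4-hydroxy-2-methoxy-5-[(3R)-7-hydroxychroman-3-yl]phenyl}chroman-7-ol (CNP0112305.1) | COc1cc(O)c([C@@H]2COc3cc(O)ccc3C2)cc1[C@@H]1c2ccc(O)cc2OC[C@H]1c1ccc(OC)c(O)c1O | target

**Step count**

Total: 21 steps. Longest linear sequence: 15 steps (steps 1–5, 9–14, 18–21); the side branches are steps 6–8 and 15–17.

**Steps most likely to fail**

Step 18. The donor-rich quinone methide is a sluggish electrophile, so discrimination between the two faces of the methide carbon may be poor, and acylation of the phenol may consume the activated acid before the methide is released. The fallback sets out from aldehyde 26 and sulfone 22 and returns at diol 31. Compounds 26 and 22 are combined with a diarylprolinol trimethylsilyl ether (20 mol %, the enantiomer that gives 4S) and a carbonate base in CH2Cl2. The enamine of 26 adds to quinone methide 29 and the phenoxide closes onto the iminium carbon, which is the known aminocatalytic formal [4+2] of aldehydes with o-quinone methides from 2-(sulfonylmethyl)phenols. Hydrolysis should leave the trans lactol (3R,4S)-7-(benzyloxy)-3-[2,3-bis(benzyloxy)-4-methoxyphenyl]-4-{4-(benzyloxy)-2-methoxy-5-[(3R)-7-(benzyloxy)chroman-3-yl]phenyl}chroman-2-ol F1, whose C3 equilibrates to trans through the open hydroxy aldehyde. NaBH4 in MeOH/THF then reduces the lactol through its open form to 31, and the route continues with step 20.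

Step 13. The aryllithium may be protonated, or the 1,2-addition may stall because the phenoxide strongly deactivates the formyl group. The fallback sets out from 10 and 18 and returns at 21. Aldehyde 10 is silylated (TBSCl, imidazole, DMF) to 4-(benzyloxy)-2-[(tert-butyldimethylsilyl)oxy]benzaldehyde F2, a neutral and more electrophilic aldehyde. Aryllithium 19, made from 18 as before, adds at −78 °C to give the silyl carbinol 2-[(tert-butyldimethylsilyl)oxy]-4-(benzyloxy)phenyl carbinol F3 (the silyl group may move to the benzylic oxygen, which is of no consequence). TBAF in THF at 0 °C removes the silyl group from either oxygen and gives 21.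

Step 14. Ionisation of the carbinol gives a long-lived cation that may alkylate the electron-rich rings of a second molecule faster than it is captured by sulfinate. The fallback sets out from 10 and 18, avoids acid and the carbinol altogether, and returns at 22. Aldehyde 10 is converted with Boc2O and catalytic DMAP into tert-butyl 5-(benzyloxy)-2-formylphenyl carbonate F4. Aryllithium 19 adds at −78 °C; on warming, the alkoxide takes over the Boc group and the phenoxide expels tert-butyl carbonate, which releases quinone methide 29 under basic conditions. Sodium p-toluenesulfinate present in the mixture adds to the methide carbon, and acidification with acetic acid at low temperature should give sulfone 22.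

**Further compounds**

F1 | step 18 | (3R,4S)-7-(benzyloxy)-3-[2,3-bis(benzyloxy)-4-methoxyphenyl]-4-{4-(benzyloxy)-2-methoxy-5-[(3R)-7-(benzyloxy)chroman-3-yl]phenyl}chroman-2-ol (anomeric mixture) | COc1cc(OCc2ccccc2)c([C@@H]2COc3cc(OCc4ccccc4)ccc3C2)cc1[C@@H]1c2ccc(OCc3ccccc3)cc2OC(O)[C@H]1c1ccc(OC)c(OCc2ccccc2)c1OCc1ccccc1
F2 | step 13 | 4-(benzyloxy)-2-[(tert-butyldimethylsilyl)oxy]benzaldehyde | CC(C)(C)[Si](C)(C)Oc1cc(OCc2ccccc2)ccc1C=O
F3 | step 13 | {4-(benzyloxy)-2-[(tert-butyldimethylsilyl)oxy]phenyl}{4-(benzyloxy)-2-methoxy-5-[(3R)-7-(benzyloxy)chroman-3-yl]phenyl}methanol (carbinol epimers) | COc1cc(OCc2ccccc2)c([C@@H]2COc3cc(OCc4ccccc4)ccc3C2)cc1C(O)c1ccc(OCc2ccccc2)cc1O[Si](C)(C)C(C)(C)C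
F4 | step 14 | tert-butyl 5-(benzyloxy)-2-formylphenyl carbonate | CC(C)(C)OC(=O)Oc1cc(OCc2ccccc2)ccc1C=O
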